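**Retrosynthetic overview** (numbering: C1 = CH2OAc carbon, chain to C16, C20 = CH2OH carbon)
1. Target ⇐ desilylation ⇐ Mislow–Evans [2,3]-sigmatropic shift of allylic sulfoxide 23, which forms the C20–O bond and the 2E olefin; 23 ⇐ α-alkylation of the sulfoxide anion with BrCH2OAc (C1–C2 bond).
2. Oxirane ⇐ anti-diol 18 via the secondary mesylate (inversion at C6); the tertiary carbinol C7 ⇐ chelate-controlled MeMgBr addition to α-hydroxy ketone 17.
3. 17 ⇐ Weinreb amide 15 (C2–C7 with the allyl sulfide; from methyl (S)-glycidate and a 2-(PhS-methyl)allyl Grignard) + homoallyllithium 16 (C8–C16).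
4. 16 ⇐ iodide 9 ⇐ methyl (R)-glycidate: isobutenyl opening, ester → alkyne, Zr-carboalumination/ethylene oxide (E-C10=C11).
5. Ring order: the molecule stays acyclic until the single oxirane is closed in step 11, before the sigmatropic step.

Assumption: both serine-derived enantiomers of methyl glycidate are taken as cheap commercial chiral starting materials, and the Grignard solution 2 is bought.

**Step 1**
Reactants: 1 methyl (2R)-oxirane-2-carboxylate; 2 (2-methylprop-1-en-1-yl)magnesium bromide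
Product: 3 methyl (2R)-2-hydroxy-5-methylhex-4-enoate
Conditions: CuI (10 mol%), THF, −78 → −30 °C; aq NH4Cl
Reagents that add atoms: none
Why: Copper-catalysed Grignard opening of the epoxide (SN2 at the unsubstituted CH2) leaves the purchased stereocentre untouched, so it becomes the (R)-carbinol C12.

**Step 2**
Reactants: 3 methyl (2R)-2-hydroxy-5-methylhex-4-enoate
Product: 4 methyl (2R)-2-[(tert-butyldimethylsilyl)oxy]-5-methylhex-4-enoate
Conditions: TBSCl, imidazole, DMF, rt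
Reagents that add atoms: tert-butyldimethylsilyl chloride CC(C)(C)[Si](C)(C)Cl
Why: Standard O-silylation of a secondary alcohol protects the carbinol for the hydride, organometallic and base steps that follow.

**Step 3**
Reactants: 4 methyl (2R)-2-[(tert-butyldimethylsilyl)oxy]-5-methylhex-4-enoate
Product: 6 tert-butyl(dimethyl){[(3R)-6-methylhept-5-en-1-yn-3-yl]oxy}silane, via aldehyde 5 (not isolated)
Conditions: DIBAL-H (1.1 eq), CH2Cl2, −78 °C; then MeOH, K2CO3, Bestmann–Ohira reagent, −78 °C → rt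
Reagents that add atoms: dimethyl (1-diazo-2-oxopropyl)phosphonate COP(=O)(OC)C(=[N+]=[N-])C(C)=O
Why: DIBAL half-reduction of the α-silyloxy ester stops at the aldehyde, which the Ohira–Bestmann (Seyferth–Gilbert) homologation converts to the terminal alkyne under K2CO3/MeOH mild enough to keep the α-stereocentre.

**Step 4**
Reactants: 6 tert-butyl(dimethyl){[(3R)-6-methylhept-5-en-1-yn-3-yl]oxy}silane
Product: 8 (3E,5R)-5-[(tert-butyldimethylsilyl)oxy]-4,8-dimethylnona-3,7-dien-1-ol, via vinylalane 7 (not isolated)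
Conditions: Me3Al (3 eq), Cp2ZrCl2 (20 mol%), CH2Cl2, 0 °C → rt; then n-BuLi, THF/hexane, −78 °C; ethylene oxide, −78 °C → rt; aq Rochelle salt
Reagents that add atoms: trimethylaluminium C[Al](C)C; ethylene oxide C1CO1
Why: Negishi zirconium-catalysed carboalumination adds Me–Al syn across the alkyne (Me on the internal carbon), and the derived alkenylalanate opens ethylene oxide with retention, which fixes the E-trisubstituted C10=C11 olefin.

**Step 5**
Reactants: 8 (3E,5R)-5-[(tert-butyldimethylsilyl)oxy]-4,8-dimethylnona-3,7-dien-1-ol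
Product: 9 tert-butyl{[(3E,5R)-1-iodo-4,8-dimethylnona-3,7-dien-5-yl]oxy}dimethylsilane
Conditions: I2, PPh3, imidazole, CH2Cl2, 0 °C
Reagents that add atoms: iodine II
Why: Appel-type (Garegg–Samuelsson) iodination converts the primary alcohol to the iodide by SN2 without touching the silyl ether or the olefins.

**Step 6**
Reactants: 10 3-chloro-2-(chloromethyl)prop-1-ene
Product: 11 {[2-(chloromethyl)prop-2-en-1-yl]sulfanyl}benzene
Conditions: PhSH (1 eq), K2CO3, acetone, 0 °C → rt; 10 in threefold excess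
Reagents that add atoms: benzenethiol Sc1ccccc1
Why: Thiolate SN2 substitution of one allylic chloride is kept to mono-substitution by the excess of the symmetric dichloride.

**Step 7**
Reactants: 11 {[2-(chloromethyl)prop-2-en-1-yl]sulfanyl}benzene; 12 methyl (2S)-oxirane-2-carboxylate
Product: 14 methyl (2S)-2-hydroxy-5-[(phenylsulfanyl)methyl]hex-5-enoate, via Grignard reagent 13 (not isolated)
Conditions: Mg, THF, 0 °C; then slow addition to 12, CuI (20 mol%), THF, −78 → −40 °C; aq NH4Cl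
Reagents that add atoms: none
Why: Copper-catalysed SN2 opening of the glycidate CH2 by the allylic Grignard, whose two termini are equivalent, gives one regioisomer and keeps the purchased (S)-stereocentre that becomes C6.

**Step 8**
Reactants: 14 methyl (2S)-2-hydroxy-5-[(phenylsulfanyl)methyl]hex-5-enoate
Product: 15 (2S)-2-hydroxy-N-methoxy-N-methyl-5-[(phenylsulfanyl)methyl]hex-5-enamide
Conditions: MeNH(OMe)·HCl, i-PrMgCl (4 eq), THF, −20 → 0 °C
Reagents that add atoms: N,O-dimethylhydroxylamine hydrochloride CNOC.Cl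
Why: Aminolysis of the ester by the in situ magnesium amide (Weinreb amide synthesis) proceeds with the hydroxyl simply carried as its alkoxide, so no protecting group is needed.

**Step 9**
Reactants: 9 tert-butyl{[(3E,5R)-1-iodo-4,8-dimethylnona-3,7-dien-5-yl]oxy}dimethylsilane; 15 (2S)-2-hydroxy-N-methoxy-N-methyl-5-[(phenylsulfanyl)methyl]hex-5-enamide
Product: 17 (5S,9E,11R)-11-[(tert-butyldimethylsilyl)oxy]-5-hydroxy-10,14-dimethyl-2-[(phenylsulfanyl)methyl]pentadeca-1,9,13-trien-6-one, via organolithium 16 (not isolated)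
Conditions: 9, t-BuLi (2.1 eq), Et2O, −78 °C; add to 15 pre-treated with i-PrMgCl (1.0 eq), THF, −78 → −20 °C; cold aq NH4Cl
Reagents that add atoms: none
Why: Iodine–lithium exchange followed by the Weinreb ketone synthesis stops at the ketone because of the chelated tetrahedral intermediate, and no stereocentre is touched.

**Step 10**
Reactants: 17 (5S,9E,11R)-11-[(tert-butyldimethylsilyl)oxy]-5-hydroxy-10,14-dimethyl-2-[(phenylsulfanyl)methyl]pentadeca-1,9,13-trien-6-one
Product: 18 (5S,6R,9E,11R)-11-[(tert-butyldimethylsilyl)oxy]-6,10,14-trimethyl-2-[(phenylsulfanyl)methyl]pentadeca-1,9,13-triene-5,6-diol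
Conditions: MeMgBr (3.5 eq), Et2O/CH2Cl2, −78 → −20 °C
Reagents that add atoms: methylmagnesium bromide C[Mg]Br
Why: Cram-chelate-controlled Grignard addition: the magnesium alkoxide and the carbonyl form a five-membered chelate and methyl attacks the face away from the C4–C5 chain, setting the tertiary carbinol as the (5S,6R) anti-diol.

**Step 11**
Reactants: 18 (5S,6R,9E,11R)-11-[(tert-butyldimethylsilyl)oxy]-6,10,14-trimethyl-2-[(phenylsulfanyl)methyl]pentadeca-1,9,13-triene-5,6-diol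
Product: 20 (2R,3R)-2-[(3E,5R)-5-[(tert-butyldimethylsilyl)oxy]-4,8-dimethylnona-3,7-dien-1-yl]-2-methyl-3-{3-[(phenylsulfanyl)methyl]but-3-en-1-yl}oxirane, via mesylate 19 (not isolated)
Conditions: MsCl, Et3N, CH2Cl2, −20 °C; then K2CO3, MeOH, rt
Reagents that add atoms: none
Why: Only the secondary hydroxyl is sulfonylated, and intramolecular Williamson closure by the tertiary alkoxide (SN2, inversion at the secondary carbon) gives the (2R,3R)-trans oxirane.

**Step 12**
Reactants: 20 (2R,3R)-2-[(3E,5R)-5-[(tert-butyldimethylsilyl)oxy]-4,8-dimethylnona-3,7-dien-1-yl]-2-methyl-3-{3-[(phenylsulfanyl)methyl]but-3-en-1-yl}oxirane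
Product: 21 (2R,3R)-3-{3-[(benzenesulfinyl)methyl]but-3-en-1-yl}-2-[(3E,5R)-5-[(tert-butyldimethylsilyl)oxy]-4,8-dimethylnona-3,7-dien-1-yl]-2-methyloxirane (both sulfur epimers)
Conditions: mCPBA (1.0 eq), NaHCO3, CH2Cl2, −78 °C
Reagents that add atoms: 3-chloroperbenzoic acid OOC(=O)c1cccc(Cl)c1
Why: Electrophilic oxidation at sulfur is far faster than olefin epoxidation at −78 °C, and the sulfoxide oxygen introduced here becomes the C20 hydroxyl oxygen.

**Step 13**
Reactants: 21 (2R,3R)-3-{3-[(benzenesulfinyl)methyl]but-3-en-1-yl}-2-[(3E,5R)-5-[(tert-butyldimethylsilyl)oxy]-4,8-dimethylnona-3,7-dien-1-yl]-2-methyloxirane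
Product: 25 (2E)-5-[(2R,3R)-3-[(3E,5R)-5-[(tert-butyldimethylsilyl)oxy]-4,8-dimethylnona-3,7-dien-1-yl]-3-methyloxiran-2-yl]-3-(hydroxymethyl)pent-2-en-1-yl acetate, via lithiated sulfoxide 22 (not isolated), via alkylated sulfoxide 23 (not isolated), via sulfenate ester 24 (not isolated)
Conditions: LDA (1.0 eq), THF, −78 °C; BrCH2OAc (1.2 eq), −78 °C; aq NH4Cl, crude taken on; P(OMe)3 (3 eq), MeOH, rt
Reagents that add atoms: bromomethyl acetate CC(=O)OCBr
Why: Evans α-alkylation of the sulfinyl-stabilised allyl anion installs C1, and the Mislow–Evans [2,3]-sigmatropic rearrangement of 23 (acetoxymethyl group pseudo-equatorial in the envelope transition state) forms the C20–O bond and the 2E olefin, the sulfenate being cleaved irreversibly by the thiophile.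

**Step 14**
Reactants: 25 (2E)-5-[(2R,3R)-3-[(3E,5R)-5-[(tert-butyldimethylsilyl)oxy]-4,8-dimethylnona-3,7-dien-1-yl]-3-methyloxiran-2-yl]-3-(hydroxymethyl)pent-2-en-1-yl acetate
Product: 26 (2E)-5-[(2R,3R)-3-[(3E,5R)-5-hydroxy-4,8-dimethylnona-3,7-dien-1-yl]-3-methyloxiran-2-yl]-3-(hydroxymethyl)pent-2-en-1-yl acetate
Conditions: TBAF, AcOH (1:1), THF, 0 °C → rt
Reagents that add atoms: none
Why: Fluoride desilylation buffered with acetic acid frees the C12 hydroxyl without cleaving the acetate or opening the oxirane, and the E-disposed acetate cannot migrate to the C20 hydroxyl.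

**Compound list**
1 | methyl (2R)-oxirane-2-carboxylate | COC(=O)[C@H]1CO1 | starting material
2 | (2-methylprop-1-en-1-yl)magnesium bromide | CC(C)=C[Mg]Br | starting material
3 | methyl (2R)-2-hydroxy-5-methylhex-4-enoate | COC(=O)[C@H](O)CC=C(C)C | intermediate
4 | methyl (2R)-2-[(tert-butyldimethylsilyl)oxy]-5-methylhex-4-enoate | COC(=O)[C@H](O[Si](C)(C)C(C)(C)C)CC=C(C)C | intermediate
5 | (2R)-2-[(tert-butyldimethylsilyl)oxy]-5-methylhex-4-enal | O=C[C@H](O[Si](C)(C)C(C)(C)C)CC=C(C)C | intermediate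
6 | tert-butyl(dimethyl){[(3R)-6-methylhept-5-en-1-yn-3-yl]oxy}silane | C#C[C@H](O[Si](C)(C)C(C)(C)C)CC=C(C)C | intermediate
7 | [(1E,3R)-3-[(tert-butyldimethylsilyl)oxy]-2,6-dimethylhepta-1,5-dien-1-yl]dimethylalumane | C[Al](C)/C=C(\C)[C@H](O[Si](C)(C)C(C)(C)C)CC=C(C)C | intermediate
8 | (3E,5R)-5-[(tert-butyldimethylsilyl)oxy]-4,8-dimethylnona-3,7-dien-1-ol | OCC/C=C(\C)[C@H](O[Si](C)(C)C(C)(C)C)CC=C(C)C | intermediate
9 | tert-butyl{[(3E,5R)-1-iodo-4,8-dimethylnona-3,7-dien-5-yl]oxy}dimethylsilane | ICC/C=C(\C)[C@H](O[Si](C)(C)C(C)(C)C)CC=C(C)C | intermediate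
10 | 3-chloro-2-(chloromethyl)prop-1-ene | ClCC(=C)CCl | starting material
11 | {[2-(chloromethyl)prop-2-en-1-yl]sulfanyl}benzene | ClCC(=C)CSc1ccccc1 | intermediate
12 | methyl (2S)-oxirane-2-carboxylate | COC(=O)[C@@H]1CO1 | starting material
13 | {2-[(phenylsulfanyl)methyl]prop-2-en-1-yl}magnesium chloride | Cl[Mg]CC(=C)CSc1ccccc1 | intermediate
14 | methyl (2S)-2-hydroxy-5-[(phenylsulfanyl)methyl]hex-5-enoate | COC(=O)[C@@H](O)CCC(=C)CSc1ccccc1 | intermediate
15 | (2S)-2-hydroxy-N-methoxy-N-methyl-5-[(phenylsulfanyl)methyl]hex-5-enamide | CON(C)C(=O)[C@@H](O)CCC(=C)CSc1ccccc1 | intermediate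
16 | [(3E,5R)-5-[(tert-butyldimethylsilyl)oxy]-4,8-dimethylnona-3,7-dien-1-yl]lithium | [Li]CC/C=C(\C)[C@H](O[Si](C)(C)C(C)(C)C)CC=C(C)C | intermediate
17 | (5S,9E,11R)-11-[(tert-butyldimethylsilyl)oxy]-5-hydroxy-10,14-dimethyl-2-[(phenylsulfanyl)methyl]pentadeca-1,9,13-trien-6-one | C=C(CSc1ccccc1)CC[C@H](O)C(=O)CC/C=C(\C)[C@H](O[Si](C)(C)C(C)(C)C)CC=C(C)C | intermediate
18 | (5S,6R,9E,11R)-11-[(tert-butyldimethylsilyl)oxy]-6,10,14-trimethyl-2-[(phenylsulfanyl)methyl]pentadeca-1,9,13-triene-5,6-diol | C=C(CSc1ccccc1)CC[C@H](O)[C@](C)(O)CC/C=C(\C)[C@H](O[Si](C)(C)C(C)(C)C)CC=C(C)C | intermediate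
19 | (5S,6R,9E,11R)-11-[(tert-butyldimethylsilyl)oxy]-6-hydroxy-6,10,14-trimethyl-2-[(phenylsulfanyl)methyl]pentadeca-1,9,13-trien-5-yl methanesulfonate | C=C(CSc1ccccc1)CC[C@H](OS(C)(=O)=O)[C@](C)(O)CC/C=C(\C)[C@H](O[Si](C)(C)C(C)(C)C)CC=C(C)C | intermediate
20 | (2R,3R)-2-[(3E,5R)-5-[(tert-butyldimethylsilyl)oxy]-4,8-dimethylnona-3,7-dien-1-yl]-2-methyl-3-{3-[(phenylsulfanyl)methyl]but-3-en-1-yl}oxirane | C=C(CSc1ccccc1)CC[C@H]1O[C@]1(C)CC/C=C(\C)[C@H](O[Si](C)(C)C(C)(C)C)CC=C(C)C | intermediate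
21 | (2R,3R)-3-{3-[(benzenesulfinyl)methyl]but-3-en-1-yl}-2-[(3E,5R)-5-[(tert-butyldimethylsilyl)oxy]-4,8-dimethylnona-3,7-dien-1-yl]-2-methyloxirane (sulfur epimers) | C=C(CS(=O)c1ccccc1)CC[C@H]1O[C@]1(C)CC/C=C(\C)[C@H](O[Si](C)(C)C(C)(C)C)CC=C(C)C | intermediate
22 | α-lithio derivative of 21 (lithium on the carbon bearing sulfur) | [Li]C(S(=O)c1ccccc1)C(=C)CC[C@H]1O[C@]1(C)CC/C=C(\C)[C@H](O[Si](C)(C)C(C)(C)C)CC=C(C)C | intermediate
23 | 2-(benzenesulfinyl)-5-[(2R,3R)-3-[(3E,5R)-5-[(tert-butyldimethylsilyl)oxy]-4,8-dimethylnona-3,7-dien-1-yl]-3-methyloxiran-2-yl]-3-methylidenepentyl acetate (mixture at C2 and sulfur) | CC(=O)OCC(S(=O)c1ccccc1)C(=C)CC[C@H]1O[C@]1(C)CC/C=C(\C)[C@H](O[Si](C)(C)C(C)(C)C)CC=C(C)C | intermediate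
24 | (2E)-5-[(2R,3R)-3-[(3E,5R)-5-[(tert-butyldimethylsilyl)oxy]-4,8-dimethylnona-3,7-dien-1-yl]-3-methyloxiran-2-yl]-3-{[(phenylsulfanyl)oxy]methyl}pent-2-en-1-yl acetate | CC(=O)OC/C=C(/COSc1ccccc1)CC[C@H]1O[C@]1(C)CC/C=C(\C)[C@H](O[Si](C)(C)C(C)(C)C)CC=C(C)C | intermediate
25 | (2E)-5-[(2R,3R)-3-[(3E,5R)-5-[(tert-butyldimethylsilyl)oxy]-4,8-dimethylnona-3,7-dien-1-yl]-3-methyloxiran-2-yl]-3-(hydroxymethyl)pent-2-en-1-yl acetate | CC(=O)OC/C=C(/CO)CC[C@H]1O[C@]1(C)CC/C=C(\C)[C@H](O[Si](C)(C)C(C)(C)C)CC=C(C)C | intermediate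
26 | (2E)-5-[(2R,3R)-3-[(3E,5R)-5-hydroxy-4,8-dimethylnona-3,7-dien-1-yl]-3-methyloxiran-2-yl]-3-(hydroxymethyl)pent-2-en-1-yl acetate (CNP0323680.1) | CC(=O)OC/C=C(/CO)CC[C@H]1O[C@]1(C)CC/C=C(\C)[C@H](O)CC=C(C)C | target

**Totals**
Total steps: 14. Longest linear sequence: 11 steps (1–5, then 9–14).

**Three steps most likely to fail**

Step 13 (alkylation and [2,3] shift). The sulfinyl allyl anion may attack the acetate carbonyl of BrCH2OAc or deprotonate it, may alkylate at the γ-carbon, or may open the oxirane intramolecularly; the E/Z ratio of the rearrangement is also not guaranteed with a 2-alkyl substituent larger than methyl. Fallback: set out from 21, deprotonate as before to 22 and trap it with monomeric formaldehyde at −78 °C to give 2-(benzenesulfinyl)-5-[(2R,3R)-3-[(3E,5R)-5-[(tert-butyldimethylsilyl)oxy]-4,8-dimethylnona-3,7-dien-1-yl]-3-methyloxiran-2-yl]-3-methylidenepentan-1-ol F3. Acetylation of F3 (Ac2O, pyridine, DMAP) rejoins the route at 23, which is treated with P(OMe)3/MeOH to give 25.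

Step 7 (allylic Grignard on the glycidate ester). The allylic Grignard 13 may add to the ester faster than copper delivers it to the epoxide. Fallback: set out from 12 and saponify (LiOH, THF/H2O, 0 °C, then dry) to lithium (2S)-oxirane-2-carboxylate F1, whose carboxylate is inert to 13. CuI-catalysed opening with 13 and acidic work-up gives (2S)-2-hydroxy-5-[(phenylsulfanyl)methyl]hex-5-enoic acid F2, and MeI/K2CO3 in DMF returns to the route at 14.

Step 4 (one-pot carboalumination and epoxide opening). The alanate transfer to ethylene oxide may be low-yielding next to the allylic silyl ether and excess aluminium reagents. Fallback: set out from 6, carboaluminate to 7 as before and quench with iodine to isolate tert-butyl{[(1E,3R)-1-iodo-2,6-dimethylhepta-1,5-dien-3-yl]oxy}dimethylsilane F4. Iodine–lithium exchange (t-BuLi, Et2O, −78 °C) gives [(1E,3R)-3-[(tert-butyldimethylsilyl)oxy]-2,6-dimethylhepta-1,5-dien-1-yl]lithium F5, which opens ethylene oxide under BF3·OEt2 activation and returns to the route at 8.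

**Further compounds**
F1 | step 7 | lithium (2S)-oxirane-2-carboxylate | [Li+].[O-]C(=O)[C@@H]1CO1
F2 | step 7 | (2S)-2-hydroxy-5-[(phenylsulfanyl)methyl]hex-5-enoic acid | OC(=O)[C@@H](O)CCC(=C)CSc1ccccc1
F3 | step 13 | 2-(benzenesulfinyl)-5-[(2R,3R)-3-[(3E,5R)-5-[(tert-butyldimethylsilyl)oxy]-4,8-dimethylnona-3,7-dien-1-yl]-3-methyloxiran-2-yl]-3-methylidenepentan-1-ol | OCC(S(=O)c1ccccc1)C(=C)CC[C@H]1O[C@]1(C)CC/C=C(\C)[C@H](O[Si](C)(C)C(C)(C)C)CC=C(C)C
F4 | step 4 | tert-butyl{[(1E,3R)-1-iodo-2,6-dimethylhepta-1,5-dien-3-yl]oxy}dimethylsilane | I/C=C(\C)[C@H](O[Si](C)(C)C(C)(C)C)CC=C(C)C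
F5 | step 4 | [(1E,3R)-3-[(tert-butyldimethylsilyl)oxy]-2,6-dimethylhepta-1,5-dien-1-yl]lithium | [Li]/C=C(\C)[C@H](O[Si](C)(C)C(C)(C)C)CC=C(C)C
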